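How much product stands after 2.0 h as the solid partner charge goes from 25.0 mM to 150 mM?

| flask | starting material | solid partner | remark | time |
|---|---|---|---|---|
| grey | 20 mM | 36 mM | run made earlier |  |
| red | 20 mM | 200 mM | run made earlier |  |
| eta | 20 mM | 25.0 mM |  | 2.0 h |
| epsilon | 20 mM | 40.0 mM |  | 2.0 h |
| beta | 20 mM | 60.0 mM |  | 2.0 h |
| gamma | 20 mM | 100 mM |  | 2.0 h |
| delta | 20 mM | 150 mM |  | 2.0 h |

| run | time / min | product / % | starting material / % |
|---|---|---|---|
| grey | 5.00 | 0 | 96.9 |
| grey | 8.00 | 0.1 | 94.6 |
| grey | 12.0 | 1.0 | 92.0 |
| grey | 20.0 | 1.0 | 87.3 |
| grey | 40.0 | 4.7 | 77.9 |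
| grey | 60.0 | 8.4 | 70.8 |
| red | 4.00 | 0 | 97.2 |
| red | 12.0 | 0.1 | 92.1 |
| red | 20.0 | 1.0 | 87.5 |
| red | 30.0 | 3.1 | 82.7 |
| red | 50.0 | 7.1 | 73.9 |
| red | 60.0 | 9.3 | 70.9 |

(each reading ± 0.3 percentage points)

- amount of product at the end, in percent of the starting material charged for eta, epsilon, beta, gamma, delta, in this order
- how that number moves from the first to the last of them (rises all the way / hardly changes / rises, then falls / falls, then rises / falls all the way)

- product is meant together with its crystals
- solid, in amounts per volume of the solution: solid partner, crystals
- on the list of suspects stand: starting material <-> open intermediate; fresh partner -> second intermediate; open intermediate + second intermediate <-> product; solid partner <-> fresh partner; crystals <-> product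
- at the start none of the solid partner is in solution
- "hardly changes" means that all values lie within two and a half points (for a concentration: within two and a half percent of the largest)

I build the flask up one process at a time.

1. Main step: the starting material opens. At 60.0 min it reads 70.8 % in the grey run and 70.9 % in the red run, a gap of 0.1 percentage points against a scatter of 0.3 points, so I leave the solid charge out of this step. With this step alone, the asked number stays at nothing.

2. Add the partner feed. Product lags, then climbs. From 20.0 min to 60.0 min the two runs gain 7.4 points and 8.3 points, although their charges are 36 mM and 200 mM, so the climb is read as zero order in the solid charge. Taking one partner per product, their mean slope is a draw of 0.0393 mM min⁻¹. Continuing that climb from the mean reading at 60.0 min, I reckon 20.6 % at 2.0 h.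

3. Add the rest. Crystals count as product, so a passage of product into crystals does not itself move the number. To see whether the solid partner of eta lasts the run, I count its life. The lasting time of eta is 10.6 h: the solid partner charge divided by the draw. Eta has the smallest charge, and its lasting time exceeds the run, so I expect a flat row.

The forecast gives 22.5 % for eta and 23 % from epsilon to delta, hardly changes, holding that “excess solid does nothing”. My reckoning stands lower, with the same shape.

The flask gives 20.9 %, 20.9 %, 20.9 %, 20.9 % and 20.9 %: hardly changes. The forecast lies 2.1 points above delta, within its margin.

    starting material ⇌ open intermediate (K = 0.920, k = 0.00710 min⁻¹)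
    fresh partner → second intermediate (k = 0.0300 min⁻¹)
    open intermediate + second intermediate ⇌ product (K = 1800 M⁻¹, k = 30.0 M⁻¹ min⁻¹)
    solid partner ⇌ fresh partner, rate k4*(cs4 - [fresh partner]) while solid is left; crystals form when [fresh partner] > cs4 (solubility = 1.60 mM, k = 0.230 min⁻¹)
    crystals ⇌ product, rate k5*(cs5 - [product]) while solid is left; crystals form when [product] > cs5 (solubility = 7.10 mM, k = 0.240 min⁻¹)

In eta, the lasting time of 10.6 h stands against 2.0 h, and at 2.00 h eta keeps 74.6 % of its solid partner, with [fresh partner] at 1.42 mM, as at 1.00 h. Carried to 20.0 h, the lasting time of epsilon is 17.0 h, shorter, and epsilon holds 0 % of its solid, while that of beta is 25.5 h, longer, and beta still holds 13.0 %.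

The earlier runs and the new flask were computed for an exercise; scatter was added.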